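**Plan**

- Retrosynthesis: the C12 acetate is removed first. Then C9–C10, C8–C9 and C6–C7 are cut in one operation, which opens the cyclopentenone (C8–C12) to an acyclic (Z)-1-chloro-1-iodoalkene carrying the C7≡C8 alkyne on C12, CO (C9) and an (E)-alkenylstannane (C1–C6).
- Enabling feature: the C9 carbonyl lies between the chlorinated alkene carbon C10 and C8, and the exocyclic C7=C8 alkene holds C6 on the carbonyl side. This is the pattern left by syn addition of a C9 acylpalladium across a C7≡C8 alkyne.
- The acyclic precursor is cut at C7–C8 and C10–C11 (two aldehyde-to-alkyne homologations) and at C13–C14 (epoxide plus acetylide), back to 2-methylenepropane-1,3-diol, hept-1-yne and methyl hex-5-ynoate.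
- Forward: the chain is built around C12 first (epoxide opening, 14Z alkene, chloroiodoalkene arm, then alkyne arm). The single ring and the dienone arise together in step 16; silyl cleavage and acetylation finish.
- Stereochemistry: C12 comes from a Sharpless epoxidation and no later step breaks a bond at C12. 14Z comes from Lindlar reduction, the haloalkene geometry from trans-hydroalumination, 5E from the stannane, and 7Z from syn acylpalladation with retentive coupling.

Key step: step 16

Remark: atoms carry prostanoid numbers (C1 ester carbon to C20) and the target is the 12R compound; the facial sense of the titanium–tartrate epoxidation is taken from the known conversion of 2-methylprop-2-en-1-ol into (S)-2-methylglycidol with L-(+)-diethyl tartrate.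

**Route**

Step 1
Reactants: 1 2-methylenepropane-1,3-diol
Product: 2 2-{[(4-methoxybenzyl)oxy]methyl}prop-2-en-1-ol
Conditions: Ag2O, 4-methoxybenzyl chloride, CH2Cl2, rt
Reagents that add atoms: 4-methoxybenzyl chloride, COc1ccc(CCl)cc1
Why: Ag2O-mediated Williamson etherification of a symmetrical diol is known to stop largely at the monoether, because the first alkylation removes the internally hydrogen-bonded, more acidic hydroxyl.

Step 2
Reactants: 2 2-{[(4-methoxybenzyl)oxy]methyl}prop-2-en-1-ol
Product: 3 [(2S)-2-{[(4-methoxybenzyl)oxy]methyl}oxiran-2-yl]methanol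
Conditions: Ti(OiPr)4 (10 mol%), L-(+)-diethyl tartrate (12 mol%), t-BuOOH, 4 Å molecular sieves, CH2Cl2, −20 °C
Reagents that add atoms: tert-butyl hydroperoxide, CC(C)(C)OO
Why: Sharpless asymmetric epoxidation of this 2-substituted allylic alcohol should deliver oxygen to the same face as in the (S)-2-methylglycidol case, which sets the quaternary carbon (later C12) as drawn in 3, while the catalytic loading with sieves limits opening of the sensitive epoxide.

Step 3
Reactants: 3 [(2S)-2-{[(4-methoxybenzyl)oxy]methyl}oxiran-2-yl]methanol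
Product: 4 triethyl{[(2S)-2-{[(4-methoxybenzyl)oxy]methyl}oxiran-2-yl]methoxy}silane
Conditions: Et3SiCl, imidazole, CH2Cl2, 0 °C
Reagents that add atoms: chlorotriethylsilane, CC[Si](Cl)(CC)CC
Why: Standard silylation of a primary alcohol under mild base masks the hydroxyl for the Lewis acid step and prepares it for direct oxidation later, the benzyl-type ether on the other arm being unable to migrate.

Step 4
Reactants: 4 triethyl{[(2S)-2-{[(4-methoxybenzyl)oxy]methyl}oxiran-2-yl]methoxy}silane; 5 hept-1-yne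
Product: 7 (2S)-2-{[(4-methoxybenzyl)oxy]methyl}-1-[(triethylsilyl)oxy]dec-4-yn-2-ol, via lithium heptynylide 6 (not isolated)
Conditions: 5, n-BuLi, THF, −78 °C; BF3·OEt2; then 4, −78 °C
Reagents that add atoms: none
Why: In this BF3-mediated epoxide alkynylation (Yamaguchi–Hirao reaction) the acetylide attacks the unsubstituted epoxide carbon in an SN2 manner, the two β-oxygens disfavouring ionisation at the quaternary carbon, so C13–C14 forms without touching the stereocentre.

Step 5
Reactants: 7 (2S)-2-{[(4-methoxybenzyl)oxy]methyl}-1-[(triethylsilyl)oxy]dec-4-yn-2-ol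
Product: 8 (2S,4Z)-2-{[(4-methoxybenzyl)oxy]methyl}-1-[(triethylsilyl)oxy]dec-4-en-2-ol
Conditions: H2 (1 atm), Pd/CaCO3 poisoned with Pb(OAc)2 (Lindlar catalyst), quinoline, EtOAc, rt
Reagents that add atoms: none
Why: Lindlar semihydrogenation adds hydrogen syn to the only alkyne and gives the 14Z alkene, the benzyl-type ether and the silyl ether being inert to the poisoned catalyst.

Step 6
Reactants: 8 (2S,4Z)-2-{[(4-methoxybenzyl)oxy]methyl}-1-[(triethylsilyl)oxy]dec-4-en-2-ol
Product: 9 (2S,4Z)-2-{[(4-methoxybenzyl)oxy]methyl}-1,2-bis[(triethylsilyl)oxy]dec-4-ene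
Conditions: Et3SiOTf, 2,6-lutidine, CH2Cl2, −78 to 0 °C
Reagents that add atoms: triethylsilyl trifluoromethanesulfonate, CC[Si](CC)(CC)OS(=O)(=O)C(F)(F)F
Why: A silyl triflate with a hindered pyridine base is the standard way to silylate a tertiary alcohol, and the resulting ether later keeps the propargylic oxygen from ionising.

Step 7
Reactants: 9 (2S,4Z)-2-{[(4-methoxybenzyl)oxy]methyl}-1,2-bis[(triethylsilyl)oxy]dec-4-ene
Product: 11 (2S,4Z)-2-{[(4-methoxybenzyl)oxy]methyl}-2-[(triethylsilyl)oxy]dec-4-enal, via alkoxysulfonium chloride 10 (not isolated)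
Conditions: (COCl)2, DMSO, CH2Cl2, −78 to −30 °C; then Et3N, −78 to 0 °C
Reagents that add atoms: none
Why: Under Swern conditions a primary triethylsilyl ether is known to be activated and oxidised directly while a tertiary silyl ether is untouched, giving the non-enolisable α-silyloxy aldehyde in one operation.

Step 8
Reactants: 11 (2S,4Z)-2-{[(4-methoxybenzyl)oxy]methyl}-2-[(triethylsilyl)oxy]dec-4-enal
Product: 12 (3R,5Z)-3-{[(4-methoxybenzyl)oxy]methyl}-3-[(triethylsilyl)oxy]undec-5-en-1-yne
Conditions: dimethyl (1-diazo-2-oxopropyl)phosphonate, K2CO3, MeOH, 0 °C to rt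
Reagents that add atoms: dimethyl (1-diazo-2-oxopropyl)phosphonate, CC(=O)C(=[N+]=[N-])P(=O)(OC)OC
Why: Ohira–Bestmann homologation converts the non-enolisable aldehyde into the terminal alkyne (C10≡C11) under carbonate conditions that leave the tertiary silyl ether intact.

Step 9
Reactants: 12 (3R,5Z)-3-{[(4-methoxybenzyl)oxy]methyl}-3-[(triethylsilyl)oxy]undec-5-en-1-yne
Product: 14 (3R,5Z)-1-chloro-3-{[(4-methoxybenzyl)oxy]methyl}-3-[(triethylsilyl)oxy]undec-5-en-1-yne, via lithium acetylide 13 (not isolated)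
Conditions: n-BuLi, THF, −78 °C; then N-chlorosuccinimide, −78 to 0 °C
Reagents that add atoms: N-chlorosuccinimide, O=C1CCC(=O)N1Cl
Why: Deprotonation of a terminal alkyne and electrophilic chlorination of the acetylide is the standard preparation of 1-chloroalkynes.

Step 10
Reactants: 14 (3R,5Z)-1-chloro-3-{[(4-methoxybenzyl)oxy]methyl}-3-[(triethylsilyl)oxy]undec-5-en-1-yne
Product: 16 (1Z,3R,5Z)-1-chloro-1-iodo-3-{[(4-methoxybenzyl)oxy]methyl}-3-[(triethylsilyl)oxy]undeca-1,5-diene, via lithium alkenylaluminate 15 (not isolated)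
Conditions: LiAlH4, THF, −30 to 0 °C; then I2, THF, −78 °C
Reagents that add atoms: iodine, II
Why: In the known trans-hydroalumination of 1-chloroalkynes with LiAlH4, hydride adds to C11 and aluminium ends on the chlorine-bearing C10 trans to the new hydrogen, so iodinolysis with retention places iodine cis to C12 (the Z haloalkene), the isolated alkene and the ethers being inert at this temperature.

Step 11
Reactants: 16 (1Z,3R,5Z)-1-chloro-1-iodo-3-{[(4-methoxybenzyl)oxy]methyl}-3-[(triethylsilyl)oxy]undeca-1,5-diene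
Product: 17 (2R,4Z)-2-[(Z)-2-chloro-2-iodoethenyl]-2-[(triethylsilyl)oxy]dec-4-en-1-ol
Conditions: DDQ, CH2Cl2/pH 7 buffer, 0 °C
Reagents that add atoms: none
Why: Oxidative cleavage of a 4-methoxybenzyl ether by DDQ is selective for the electron-rich benzyl ether over the silyl ether, the electron-poor haloalkene and the isolated alkene.

Step 12
Reactants: 17 (2R,4Z)-2-[(Z)-2-chloro-2-iodoethenyl]-2-[(triethylsilyl)oxy]dec-4-en-1-ol
Product: 18 (2R,4Z)-2-[(Z)-2-chloro-2-iodoethenyl]-2-[(triethylsilyl)oxy]dec-4-enal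
Conditions: Dess–Martin periodinane, NaHCO3, CH2Cl2, 0 °C to rt
Reagents that add atoms: none
Why: Dess–Martin oxidation of a hindered primary alcohol under buffered conditions gives the aldehyde, which cannot epimerise because its α-carbon is fully substituted.

Step 13
Reactants: 18 (2R,4Z)-2-[(Z)-2-chloro-2-iodoethenyl]-2-[(triethylsilyl)oxy]dec-4-enal
Product: 19 triethyl{[(1Z,3R,5Z)-1-chloro-3-ethynyl-1-iodoundeca-1,5-dien-3-yl]oxy}silane
Conditions: dimethyl (1-diazo-2-oxopropyl)phosphonate, K2CO3, MeOH, 0 °C to rt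
Reagents that add atoms: dimethyl (1-diazo-2-oxopropyl)phosphonate, CC(=O)C(=[N+]=[N-])P(=O)(OC)OC
Why: A second Ohira–Bestmann homologation installs the C7≡C8 alkyne, the carbonate base being too weak to dehydrohalogenate the alkyl-substituted dihaloalkene at this temperature.

Step 14
Reactants: 20 methyl hex-5-ynoate
Product: 21 methyl 6-bromohex-5-ynoate
Conditions: N-bromosuccinimide, AgNO3 (cat.), acetone, rt
Reagents that add atoms: N-bromosuccinimide, O=C1CCC(=O)N1Br
Why: Silver-catalysed electrophilic bromination of a terminal alkyne is a standard route to 1-bromoalkynes and tolerates the ester.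

Step 15
Reactants: 21 methyl 6-bromohex-5-ynoate
Product: 23 methyl (5E)-6-(tributylstannyl)hex-5-enoate, via bromoalkenylstannane 22 (not isolated)
Conditions: Bu3SnH (2.2 equiv), PdCl2(PPh3)2 (2 mol%), THF, rt
Reagents that add atoms: tributyltin hydride, CCCC[SnH](CCCC)CCCC
Why: Palladium-catalysed hydrostannation of a 1-bromoalkyne places tin on the brominated carbon by syn addition and the second equivalent of tin hydride reduces the C–Br bond with retention, the known selective route to (E)-1-stannylalkenes.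

Step 16
Reactants: 19 triethyl{[(1Z,3R,5Z)-1-chloro-3-ethynyl-1-iodoundeca-1,5-dien-3-yl]oxy}silane; 23 methyl (5E)-6-(tributylstannyl)hex-5-enoate; 24 carbon monoxide
Product: 25 methyl (5E,7Z,12R,14Z)-10-chloro-9-oxo-12-[(triethylsilyl)oxy]prosta-5,7,10,14-tetraen-1-oate
Conditions: Pd(PPh3)4 (10 mol%), CO (1 atm), THF, 55 °C, 23 (1.3 equiv) added slowly
Reagents that add atoms: none
Why: Proposed new method: zerovalent palladium should insert into the C10–I bond in preference to the stronger C10–Cl bond, CO insertion gives the C9 acylpalladium, and its syn addition across the C7≡C8 alkyne closes the cyclopentenone and leaves palladium on C7 cis to the new carbonyl. Transmetalation from the (E)-alkenylstannane 23 and reductive elimination then join C6 to C7 with retention at both alkenes, so the 5E,7Z dienone follows from the mechanism. The closest known reaction types are the cyclic acylpalladation of alkyne- or alkene-tethered vinyl iodides under CO and the Stille interception of alkenylpalladium intermediates in carbopalladation cascades, which have not been combined on a 1-chloro-1-iodoalkene. The one ring is closed in the 5-exo-dig mode, since the 6-endo mode would require an anti addition. No stereocentre is formed, and C12 is a spectator whose silyl ether prevents propargylic ionisation. The step needs alkyne insertion to outrun acyl–stannane coupling, which the five-ring tether and slow addition of 23 should secure, and transmetalation at C7 to outrun a second CO insertion, which the low CO pressure and chelation of the C7 palladium by the C9 carbonyl should favour.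

Step 17
Reactants: 25 methyl (5E,7Z,12R,14Z)-10-chloro-9-oxo-12-[(triethylsilyl)oxy]prosta-5,7,10,14-tetraen-1-oate
Product: 26 methyl (5E,7Z,12R,14Z)-10-chloro-12-hydroxy-9-oxoprosta-5,7,10,14-tetraen-1-oate
Conditions: HF·pyridine, pyridine, THF, 0 °C
Reagents that add atoms: none
Why: Buffered HF·pyridine cleaves the tertiary triethylsilyl ether by fluoride-assisted desilylation without the basic conditions that the cross-conjugated chlorodienone would not tolerate.

Step 18
Reactants: 26 methyl (5E,7Z,12R,14Z)-10-chloro-12-hydroxy-9-oxoprosta-5,7,10,14-tetraen-1-oate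
Product: 27 methyl (5E,7Z,12R,14Z)-12-acetoxy-10-chloro-9-oxoprosta-5,7,10,14-tetraen-1-oate
Conditions: Ac2O, DMAP (cat.), Et3N, CH2Cl2, 0 °C to rt
Reagents that add atoms: acetic anhydride, CC(=O)OC(C)=O
Why: DMAP-catalysed acylation is the established way to acetylate the hindered tertiary C12 hydroxyl of cross-conjugated cyclopentenones of this class, and only the O–H bond reacts, so C12 keeps its configuration.

**Compound list**

1 | 2-methylenepropane-1,3-diol | C=C(CO)CO | starting material
2 | 2-{[(4-methoxybenzyl)oxy]methyl}prop-2-en-1-ol | C=C(CO)COCc1ccc(OC)cc1 | intermediate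
3 | [(2S)-2-{[(4-methoxybenzyl)oxy]methyl}oxiran-2-yl]methanol | OC[C@@]1(COCc2ccc(OC)cc2)CO1 | intermediate
4 | triethyl{[(2S)-2-{[(4-methoxybenzyl)oxy]methyl}oxiran-2-yl]methoxy}silane | CC[Si](CC)(CC)OC[C@@]1(COCc2ccc(OC)cc2)CO1 | intermediate
5 | hept-1-yne | CCCCCC#C | starting material
6 | lithium hept-1-yn-1-ide | [Li]C#CCCCCC | intermediate
7 | (2S)-2-{[(4-methoxybenzyl)oxy]methyl}-1-[(triethylsilyl)oxy]dec-4-yn-2-ol | CCCCCC#CC[C@@](O)(CO[Si](CC)(CC)CC)COCc1ccc(OC)cc1 | intermediate
8 | (2S,4Z)-2-{[(4-methoxybenzyl)oxy]methyl}-1-[(triethylsilyl)oxy]dec-4-en-2-ol | CCCCC/C=C\C[C@@](O)(CO[Si](CC)(CC)CC)COCc1ccc(OC)cc1 | intermediate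
9 | (2S,4Z)-2-{[(4-methoxybenzyl)oxy]methyl}-1,2-bis[(triethylsilyl)oxy]dec-4-ene | CCCCC/C=C\C[C@@](O[Si](CC)(CC)CC)(CO[Si](CC)(CC)CC)COCc1ccc(OC)cc1 | intermediate
10 | {[(2S,4Z)-2-{[(4-methoxybenzyl)oxy]methyl}-2-[(triethylsilyl)oxy]dec-4-en-1-yl]oxy}dimethylsulfonium chloride | CCCCC/C=C\C[C@@](O[Si](CC)(CC)CC)(CO[S+](C)C)COCc1ccc(OC)cc1.[Cl-] | intermediate
11 | (2S,4Z)-2-{[(4-methoxybenzyl)oxy]methyl}-2-[(triethylsilyl)oxy]dec-4-enal | CCCCC/C=C\C[C@@](O[Si](CC)(CC)CC)(C=O)COCc1ccc(OC)cc1 | intermediate
12 | (3R,5Z)-3-{[(4-methoxybenzyl)oxy]methyl}-3-[(triethylsilyl)oxy]undec-5-en-1-yne | CCCCC/C=C\C[C@@](O[Si](CC)(CC)CC)(C#C)COCc1ccc(OC)cc1 | intermediate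
13 | lithium acetylide of 12 (lithium on the terminal alkyne carbon) | CCCCC/C=C\C[C@@](O[Si](CC)(CC)CC)(C#C[Li])COCc1ccc(OC)cc1 | intermediate
14 | (3R,5Z)-1-chloro-3-{[(4-methoxybenzyl)oxy]methyl}-3-[(triethylsilyl)oxy]undec-5-en-1-yne | CCCCC/C=C\C[C@@](O[Si](CC)(CC)CC)(C#CCl)COCc1ccc(OC)cc1 | intermediate
15 | lithium [(1E,3R,5Z)-1-chloro-3-{[(4-methoxybenzyl)oxy]methyl}-3-[(triethylsilyl)oxy]undeca-1,5-dien-1-yl]trihydridoaluminate (aluminium cis to C3) | CCCCC/C=C\C[C@@](O[Si](CC)(CC)CC)(/C=C(\[AlH3-])Cl)COCc1ccc(OC)cc1.[Li+] | intermediate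
16 | (1Z,3R,5Z)-1-chloro-1-iodo-3-{[(4-methoxybenzyl)oxy]methyl}-3-[(triethylsilyl)oxy]undeca-1,5-diene | CCCCC/C=C\C[C@@](O[Si](CC)(CC)CC)(/C=C(\I)Cl)COCc1ccc(OC)cc1 | intermediate
17 | (2R,4Z)-2-[(Z)-2-chloro-2-iodoethenyl]-2-[(triethylsilyl)oxy]dec-4-en-1-ol | CCCCC/C=C\C[C@@](O[Si](CC)(CC)CC)(/C=C(\I)Cl)CO | intermediate
18 | (2R,4Z)-2-[(Z)-2-chloro-2-iodoethenyl]-2-[(triethylsilyl)oxy]dec-4-enal | CCCCC/C=C\C[C@@](O[Si](CC)(CC)CC)(/C=C(\I)Cl)C=O | intermediate
19 | triethyl{[(1Z,3R,5Z)-1-chloro-3-ethynyl-1-iodoundeca-1,5-dien-3-yl]oxy}silane | CCCCC/C=C\C[C@@](O[Si](CC)(CC)CC)(/C=C(\I)Cl)C#C | intermediate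
20 | methyl hex-5-ynoate | C#CCCCC(=O)OC | starting material
21 | methyl 6-bromohex-5-ynoate | BrC#CCCCC(=O)OC | intermediate
22 | methyl (5E)-6-bromo-6-(tributylstannyl)hex-5-enoate | COC(=O)CCC/C=C(\Br)[Sn](CCCC)(CCCC)CCCC | intermediate
23 | methyl (5E)-6-(tributylstannyl)hex-5-enoate | CCCC[Sn](CCCC)(CCCC)/C=C/CCCC(=O)OC | intermediate
24 | carbon monoxide | [C-]#[O+] | starting material
25 | methyl (5E,7Z,12R,14Z)-10-chloro-9-oxo-12-[(triethylsilyl)oxy]prosta-5,7,10,14-tetraen-1-oate | CCCCC/C=C\C[C@@]1(O[Si](CC)(CC)CC)C=C(Cl)C(=O)/C1=C\C=C\CCCC(=O)OC | intermediate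
26 | methyl (5E,7Z,12R,14Z)-10-chloro-12-hydroxy-9-oxoprosta-5,7,10,14-tetraen-1-oate | CCCCC/C=C\C[C@@]1(O)C=C(Cl)C(=O)/C1=C\C=C\CCCC(=O)OC | intermediate
27 | methyl (5E,7Z,12R,14Z)-12-acetoxy-10-chloro-9-oxoprosta-5,7,10,14-tetraen-1-oate | CCCCC/C=C\C[C@@]1(OC(C)=O)C=C(Cl)C(=O)/C1=C\C=C\CCCC(=O)OC | target

**Step count and risks**

Total steps: 18. Longest linear sequence: 16 (steps 1–13 and 16–18, from 2-methylenepropane-1,3-diol); steps 14–15 make the stannane in a side branch.

**Step 16 (labelled as a new method).** The cascade may leak in three ways: the stannane may capture the C9 acylpalladium before it adds to the alkyne, the C7 alkenylpalladium may take up a second CO before transmetalation, or the vinyl iodide may couple without CO. The fallback sets out from 19 and returns at 25, building the ring and the C7=C8 alkene separately by the aldol route that is established for cross-conjugated cyclopentenone prostanoids.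
- Hydroboration of the terminal alkyne of 19 with dicyclohexylborane and oxidation with NaBO3·4H2O would give (3S,5Z)-3-[(Z)-2-chloro-2-iodoethenyl]-3-[(triethylsilyl)oxy]undec-5-enal F1.
- Intramolecular Nozaki–Hiyama–Kishi addition (CrCl2, NiCl2 cat., DMF), in line with the known addition of α-chloroalkenylchromium species to aldehydes, would close C9–C10 to (4S)-2-chloro-4-[(2Z)-oct-2-en-1-yl]-4-[(triethylsilyl)oxy]cyclopent-2-en-1-ol F2.
- Dess–Martin oxidation would give (4S)-2-chloro-4-[(2Z)-oct-2-en-1-yl]-4-[(triethylsilyl)oxy]cyclopent-2-en-1-one F3.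
- The aldehyde partner methyl (5E)-7-oxohept-5-enoate F4 would come from methyl 5-oxopentanoate and (triphenylphosphoranylidene)acetaldehyde by Wittig reaction.
- The lithium enolate of F3 (LiN(SiMe3)2, THF, −78 °C) would add to F4 to give methyl (5E,14Z)-10-chloro-7-hydroxy-9-oxo-12-[(triethylsilyl)oxy]prosta-5,10,14-trienoate F5 (C12 as in 25, mixed at C7 and C8).
- Mesylation and elimination (MsCl, Et3N) would give 25 together with methyl (5E,7E,12R,14Z)-10-chloro-9-oxo-12-[(triethylsilyl)oxy]prosta-5,7,10,14-tetraen-1-oate F6.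
- The elimination is not expected to control the C7 geometry and may favour F6, so 25 would be separated and F6 re-equilibrated by irradiation.

**Step 10.** Hydride delivery to the hindered chloroalkyne, which has no directing group, may be slow, and the α-chloroalkenyl aluminate may lose chloride and collapse to the alkyne before iodine is added. The fallback sets out from 14 and returns at 16, using hydroxyl-directed delivery.
- Bu4NF in THF would remove the tertiary silyl ether to give (3R,5Z)-1-chloro-3-{[(4-methoxybenzyl)oxy]methyl}undec-5-en-1-yn-3-ol F7.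
- NaAlH2(OCH2CH2OCH3)2 in THF at −40 °C would deliver hydride to C11 from the alkoxyaluminate and hold aluminium on C10 cis to C12 in a five-membered chelate; iodine at −78 °C would then give (1Z,3R,5Z)-1-chloro-1-iodo-3-{[(4-methoxybenzyl)oxy]methyl}undeca-1,5-dien-3-ol F8.
- Et3SiOTf and 2,6-lutidine would return 16.

**Step 4.** The Lewis acid may ionise the 2,2-disubstituted epoxide toward the quaternary carbon (rearrangement or attack at the wrong carbon) or strip the primary silyl ether. The fallback sets out from 4 and returns at 8 without a Lewis acid and without the alkyne stage. Lithium di[(Z)-hept-1-en-1-yl]cuprate, Li[Cu(CH=CHC5H11)2], made by syn carbocupration of acetylene with lithium dipentylcuprate (from n-pentyllithium and CuBr·SMe2), would open the epoxide at its CH2 terminus and bring the 14Z alkene with it. Step 5 is then skipped, and no compound outside the list is made (F0).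

Further compounds
F1 | step 16 | (3S,5Z)-3-[(Z)-2-chloro-2-iodoethenyl]-3-[(triethylsilyl)oxy]undec-5-enal | CCCCC/C=C\C[C@@](O[Si](CC)(CC)CC)(/C=C(\I)Cl)CC=O
F2 | step 16 | (4S)-2-chloro-4-[(2Z)-oct-2-en-1-yl]-4-[(triethylsilyl)oxy]cyclopent-2-en-1-ol (C1 epimers) | CCCCC/C=C\C[C@@]1(O[Si](CC)(CC)CC)C=C(Cl)C(O)C1
F3 | step 16 | (4S)-2-chloro-4-[(2Z)-oct-2-en-1-yl]-4-[(triethylsilyl)oxy]cyclopent-2-en-1-one | CCCCC/C=C\C[C@@]1(O[Si](CC)(CC)CC)C=C(Cl)C(=O)C1
F4 | step 16 | methyl (5E)-7-oxohept-5-enoate | O=C/C=C/CCCC(=O)OC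
F5 | step 16 | methyl (5E,14Z)-10-chloro-7-hydroxy-9-oxo-12-[(triethylsilyl)oxy]prosta-5,10,14-trienoate (C12 as in 25, mixed at C7 and C8) | CCCCC/C=C\C[C@@]1(O[Si](CC)(CC)CC)C=C(Cl)C(=O)C1C(O)/C=C/CCCC(=O)OC
F6 | step 16 | methyl (5E,7E,12R,14Z)-10-chloro-9-oxo-12-[(triethylsilyl)oxy]prosta-5,7,10,14-tetraen-1-oate | CCCCC/C=C\C[C@@]1(O[Si](CC)(CC)CC)C=C(Cl)C(=O)/C1=C/C=C/CCCC(=O)OC
F7 | step 10 | (3R,5Z)-1-chloro-3-{[(4-methoxybenzyl)oxy]methyl}undec-5-en-1-yn-3-ol | CCCCC/C=C\C[C@@](O)(C#CCl)COCc1ccc(OC)cc1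
F8 | step 10 | (1Z,3R,5Z)-1-chloro-1-iodo-3-{[(4-methoxybenzyl)oxy]methyl}undeca-1,5-dien-3-ol | CCCCC/C=C\C[C@@](O)(/C=C(\I)Cl)COCc1ccc(OC)cc1
F0 | step 4 | none | none
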